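The route cuts the five-membered ring's substituents back to a cyclopentenone. The contiguous triad C1 (quaternary, methyl), C5 (ring-fusion CH) and C6 (carbinol), flanked by the C4 oxygen, is the footprint of conjugate methylation followed by aldol capture. One copper-catalysed operation unites 3-(benzyloxymethyl)cyclopent-2-enone, trimethylaluminium and a citramalate-derived C6–C9 aldehyde whose C8/C9 oxygens are tied as an acetonide. It forms C1–CH3 and C5–C6 and sets C1, C5 and C6, while C8 is carried in. The C4 ketone then takes the isopropyl unit. A samarium pinacol coupling of the C9 and C10 aldehydes closes the seven-membered ring, and two angelate esters finish the target.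

Key step: step 6

**Numbering and faces.** C1 is the quaternary ring-fusion carbon, C2–C3 are CH2, C4 is the isopropyl carbinol and C5 is the ring-fusion CH. C6–C10 run round the seven-membered ring: C6 and C10 are ester carbons, C7 is CH2, C8 is the methyl carbinol and C9 is the free carbinol. β is the face of the C1 methyl. "Daucane" means the bicyclo[5.3.0]decane skeleton with methyl on C1 and C8 and isopropyl on C4. "9,10-Secodaucane" lacks the C9–C10 bond.

**Target configuration.** The target is 1R,4S,5R,6R,8S,9R,10R. The ring fusion is trans (H5 α), the C4 hydroxyl is β, and O6, O8, O9 and O10 are all α.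

**Protecting-group logic.**
- O8 and O9 travel together as an acetonide.
- O10 is a benzyl ether, lost in the same hydrogenation that turns isopropenyl into isopropyl.
- Only O6 needs its own protection step.

**Assumption.** The sense of induction of the copper catalyst follows the ligand antipode, so the antipode that gives 1R is taken. This can be checked on the protonated conjugate adduct before aldehyde is committed.

**Step 1**
Reactants: 1 tributyltin hydride; 2 benzyl chloromethyl ether
Product: 4 (benzyloxymethyl)tributylstannane, via tributylstannyllithium 3 (not isolated)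
Conditions: LDA, THF, 0 °C; then 2, −78 °C → rt
Reagents that add atoms: none
Why: Deprotonation of the Sn–H bond gives a stannyl anion that displaces chloride from the activated α-chloro ether (SN2 alkylation of a stannyllithium), the standard entry to α-alkoxymethylstannanes.

**Step 2**
Reactants: 4 (benzyloxymethyl)tributylstannane; 5 3-ethoxycyclopent-2-en-1-one
Product: 8 3-(benzyloxymethyl)cyclopent-2-en-1-one, via benzyloxymethyllithium 6 (not isolated), via tertiary allylic alcohol adduct 7 (not isolated)
Conditions: n-BuLi, THF, −78 °C; add 5, −78 °C; then 1 M HCl, 0 °C → rt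
Reagents that add atoms: water, O
Why: Tin–lithium exchange gives an α-alkoxy organolithium (kept cold so that it does not undergo Wittig rearrangement) that adds 1,2 to the vinylogous ester, and acid then ionises the tertiary allylic alcohol and hydrolyses the enol ether with carbonyl transposition (Stork–Danheiser sequence).

**Step 3**
Reactants: 9 (S)-citramalic acid
Product: 10 (2S)-2-methylbutane-1,2,4-triol
Conditions: BH3·SMe2, B(OMe)3, THF, 0 °C → rt; MeOH quench
Reagents that add atoms: none
Why: Borane reduces both carboxylic acids under non-basic conditions, so the tertiary carbinol centre (future C8) is untouched and keeps its S configuration.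

**Step 4**
Reactants: 10 (2S)-2-methylbutane-1,2,4-triol
Product: 11 2-[(4S)-2,2,4-trimethyl-1,3-dioxolan-4-yl]ethan-1-ol
Conditions: Me2C(OMe)2, TsOH·H2O (cat.), acetone, rt
Reagents that add atoms: 2,2-dimethoxypropane, COC(C)(C)OC
Why: Equilibrium-controlled ketalisation picks the 1,2-diol because the dioxolane avoids the syn-diaxial methyl contacts of the alternative 4,4-disubstituted 1,3-dioxane, which leaves the future C6 alcohol free.

**Step 5**
Reactants: 11 2-[(4S)-2,2,4-trimethyl-1,3-dioxolan-4-yl]ethan-1-ol
Product: 12 [(4S)-2,2,4-trimethyl-1,3-dioxolan-4-yl]acetaldehyde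
Conditions: TEMPO (cat.), PhI(OAc)2, CH2Cl2, rt
Reagents that add atoms: none
Why: Oxoammonium (TEMPO) oxidation stops at the aldehyde under nearly neutral conditions, which avoids β-elimination of the C8 oxygen and cannot touch the fully substituted stereocentre.

**Step 6**
Reactants: 8 3-(benzyloxymethyl)cyclopent-2-en-1-one; 13 trimethylaluminium; 12 [(4S)-2,2,4-trimethyl-1,3-dioxolan-4-yl]acetaldehyde
Product: 15 (2R,3R)-3-[(benzyloxy)methyl]-2-{(1R)-1-hydroxy-2-[(4S)-2,2,4-trimethyl-1,3-dioxolan-4-yl]ethyl}-3-methylcyclopentan-1-one, via dimethylaluminium enolate 14 (not isolated)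
Conditions: Cu(OTf)2 (5 mol %), chiral bidentate sulfonate-NHC·Ag(I) complex (2.5 mol %), 13 (1.5 equiv), THF, −78 → −50 °C; then 12 (1.5 equiv), −78 → −40 °C; cold aq. Rochelle salt
Reagents that add atoms: trimethylaluminium 13, C[Al](C)C
Why: A chiral NHC–methylcopper species formed from the copper salt and 13 binds the aluminium-activated enone and transfers methyl to C1 by oxidative addition/reductive elimination, leaving the regiodefined C4–O/C5 dimethylaluminium enolate 14; this is the known copper-catalysed asymmetric conjugate addition of trialkylaluminium reagents to 3-substituted cyclopentenones with aldol interception of the enolate. C1 is set by the ligand, which shields one enantioface of the flat enone. Aldehyde 12 then binds to aluminium and reacts through a closed six-membered chair (Zimmerman–Traxler), and because the ring locks the enolate in the E(O) geometry the aldehyde chain sits equatorial and C5/C6 come out anti, which sets C6. C5 is set by the new quaternary centre, since the aldehyde approaches the enolate face that carries the methyl group, away from the longer CH2OBn arm (bulkier still when complexed by methylaluminium), so C6 and C10 end up trans as the trans ring fusion requires. No ring is closed; two C–C bonds (C1–CH3, C5–C6) and three stereocentres arise while C8 arrives unchanged with 12. The step needs 1,4- over 1,2-methyl transfer (secured by copper), enolate rather than residual Me–Al addition to 12 (small excess of 13, THF complexation, low temperature) and no dehydration or retro-aldol (cold tartrate quench, and an aldehyde with no acidic OH and no strongly chelating site).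

**Step 7**
Reactants: 15 aldol from step 6
Product: 16 (2R,3R)-3-[(benzyloxy)methyl]-2-{(1R)-1-[(tert-butyldimethylsilyl)oxy]-2-[(4S)-2,2,4-trimethyl-1,3-dioxolan-4-yl]ethyl}-3-methylcyclopentan-1-one
Conditions: TBSOTf, 2,6-lutidine, CH2Cl2, −78 → 0 °C
Reagents that add atoms: tert-butyldimethylsilyl triflate, CC(C)(C)[Si](C)(C)OS(=O)(=O)C(F)(F)F
Why: A silyl triflate with a hindered pyridine base silylates the aldol hydroxyl before retro-aldol or enolisation can start, and O6 must be masked so that it is neither oxidised nor able to form lactols with the later aldehydes.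

**Step 8**
Reactants: 16 silyloxy ketone
Product: 17 (1R,2R,3R)-3-[(benzyloxy)methyl]-2-{(1R)-1-[(tert-butyldimethylsilyl)oxy]-2-[(4S)-2,2,4-trimethyl-1,3-dioxolan-4-yl]ethyl}-3-methyl-1-(prop-1-en-2-yl)cyclopentan-1-ol
Conditions: CH2=C(CH3)MgBr, anhydrous CeCl3, THF, −78 → −20 °C; aq. NH4Cl
Reagents that add atoms: isopropenylmagnesium bromide, CC(=C)[Mg]Br
Why: Organocerium 1,2-addition (low basicity, high oxophilicity) suppresses enolisation and β-elimination, the sp2 nucleophile cannot reduce the ketone by β-hydride transfer as an isopropyl metal could, and it attacks C4 from the α face, opposite the adjacent C5 side chain and the C1 methyl, to give the 4β-alcohol.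

**Step 9**
Reactants: 17 isopropenyl carbinol
Product: 19 (1R,4S,5R,6R,8S)-6-(tert-butyldimethylsilyloxy)-9,10-secodaucane-4,8,9,10-tetraol, via debenzylated isopropyl carbinol 18 (not isolated)
Conditions: H2 (1 atm), 10% Pd/C, MeOH, rt; filter; CSA (10 mol %), MeOH, 0 °C → rt; Et3N quench
Reagents that add atoms: none
Why: Heterogeneous hydrogenation saturates the 1,1-disubstituted alkene to isopropyl and hydrogenolyses the benzyl ether in one pass, and acid-catalysed transketalisation with methanol then frees the C8/C9 diol faster than it touches the hindered secondary TBS ether, with no stereocentre affected.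

**Step 10**
Reactants: 19 tetraol
Product: 20 (1R,4S,5R,6R,8S)-6-(tert-butyldimethylsilyloxy)-4,8-dihydroxy-9,10-secodaucane-9,10-dial
Conditions: (COCl)2, DMSO, CH2Cl2, −78 °C; Et3N, → 0 °C; used crude
Reagents that add atoms: none
Why: Swern oxidation converts both primary alcohols into aldehydes, cannot oxidise the two tertiary alcohols, does not cleave the C8–C9 glycol as iodine(III) or periodate reagents might, and neither aldehyde has an α-hydrogen that could epimerise.

**Step 11**
Reactants: 20 dialdehyde
Product: 21 (1R,4S,5R,6R,8S,9R,10R)-6-(tert-butyldimethylsilyloxy)daucane-4,8,9,10-tetraol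
Conditions: SmI2 (4 equiv), t-BuOH (2 equiv), THF, slow addition of 20 (high dilution), −78 °C → rt; aq. NaHCO3/Na2S2O3
Reagents that add atoms: none
Why: In this intramolecular samarium(II) pinacol coupling (7-membered closure helped by the trans-disposed arms and two fully substituted centres) both oxygens are held on samarium(III), which gives the cis-diol, and the α,α face follows because O10 then lies anti to the C1 methyl with C2 anti to the forming bond (Felkin-type) while O9 stays beside the samarium-binding free C8 hydroxyl.

**Step 12**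
Reactants: 21 tetraol
Product: 22 (1R,4S,5R,6R,8S,9R,10R)-6-(tert-butyldimethylsilyloxy)-8,9-(isopropylidenedioxy)daucane-4,10-diol
Conditions: Me2C(OMe)2, PPTS (10 mol %), CH2Cl2, rt (equilibrating)
Reagents that add atoms: 2,2-dimethoxypropane, COC(C)(C)OC
Why: Under thermodynamic ketalisation a dioxolane over C9–C10 would force towards eclipsing a bond whose two ends carry the fully substituted C8 and C1 and their two β-methyl groups, whereas bridging O8/O9 only presses C7H2 against C10H and gains from the gem-disubstitution at C8, O4 has no cis-vicinal partner and O6 is silylated, so the 8,9-acetonide should accumulate and leave O10 free.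

**Step 13**
Reactants: 22 silyl ether acetonide
Product: 23 (1R,4S,5R,6R,8S,9R,10R)-8,9-(isopropylidenedioxy)daucane-4,6,10-triol
Conditions: TBAF, THF, rt → 45 °C
Reagents that add atoms: none
Why: Fluoride-induced desilylation frees O6 under conditions that leave the acetonide and the free alcohols untouched.

**Step 14**
Reactants: 23 triol acetonide; 24 angelic acid
Product: 26 (1R,4S,5R,6R,8S,9R,10R)-6,10-bis(angeloyloxy)-8,9-(isopropylidenedioxy)daucan-4-ol, via angelic 2,4,6-trichlorobenzoic anhydride 25 (not isolated)
Conditions: 24 (excess), 2,4,6-Cl3C6H2COCl, Et3N, toluene, rt; then 23, 80 °C (no DMAP)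
Reagents that add atoms: angelic acid 24, C/C=C(/C)C(=O)O
Why: Mixed-anhydride (Yamaguchi-type) esterification run without a nucleophilic pyridine catalyst is the established way to place angelates on hindered secondary alcohols without Z→E isomerisation, and only O6 and O10 react because O4 is tertiary and O8/O9 are locked in the acetonide.

**Step 15**
Reactants: 26 bis-angelate acetonide
Product: 27 (1R,4S,5R,6R,8S,9R,10R)-6,10-bis(angeloyloxy)daucane-4,8,9-triol (CNP0194216.1)
Conditions: AcOH–H2O (4:1), 45 °C
Reagents that add atoms: none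
Why: Mild aqueous-acid hydrolysis of the isopropylidene ketal frees O8 and O9 under conditions in which hindered conjugated esters neither hydrolyse nor migrate as they would under base and the tertiary C4 alcohol does not ionise.

**Compound list**

1 | tributyltin hydride | CCCC[SnH](CCCC)CCCC | starting material
2 | benzyl chloromethyl ether | ClCOCc1ccccc1 | starting material
3 | tributylstannyllithium | [Li][Sn](CCCC)(CCCC)CCCC | intermediate
4 | (benzyloxymethyl)tributylstannane | CCCC[Sn](CCCC)(CCCC)COCc1ccccc1 | intermediate
5 | 3-ethoxycyclopent-2-en-1-one | CCOC1=CC(=O)CC1 | starting material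
6 | benzyloxymethyllithium | [Li]COCc1ccccc1 | intermediate
7 | 1-(benzyloxymethyl)-3-ethoxycyclopent-2-en-1-ol (racemic) | CCOC1=CC(O)(COCc2ccccc2)CC1 | intermediate
8 | 3-(benzyloxymethyl)cyclopent-2-en-1-one | O=C1C=C(COCc2ccccc2)CC1 | intermediate
9 | (S)-citramalic acid | OC(=O)C[C@](C)(O)C(O)=O | starting material
10 | (2S)-2-methylbutane-1,2,4-triol | OCC[C@](C)(O)CO | intermediate
11 | 2-[(4S)-2,2,4-trimethyl-1,3-dioxolan-4-yl]ethan-1-ol | OCC[C@](C)(O1)COC1(C)C | intermediate
12 | [(4S)-2,2,4-trimethyl-1,3-dioxolan-4-yl]acetaldehyde (C6–C9) | O=CC[C@](C)(O1)COC1(C)C | intermediate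
13 | trimethylaluminium | C[Al](C)C | starting material
14 | dimethylaluminium (R)-3-(benzyloxymethyl)-3-methylcyclopent-1-en-1-olate | C[Al](C)OC1=C[C@](C)(COCc2ccccc2)CC1 | intermediate
15 | anti aldol, 1R,5R,6R,8S, C6 chain trans to CH2OBn | O[C@H](C[C@](C)(O1)COC1(C)C)[C@@H]2C(=O)CC[C@@]2(C)COCc3ccccc3 | intermediate
16 | O6-TBS ether of 15 | CC(C)(C)[Si](C)(C)O[C@H](C[C@](C)(O1)COC1(C)C)[C@@H]2C(=O)CC[C@@]2(C)COCc3ccccc3 | intermediate
17 | 4β-hydroxy-4α-isopropenyl adduct of 16 | CC(C)(C)[Si](C)(C)O[C@H](C[C@](C)(O1)COC1(C)C)[C@@H]2[C@@](O)(C(C)=C)CC[C@@]2(C)COCc3ccccc3 | intermediate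
18 | (1S,2R,3R)-2-{(1R)-1-[(tert-butyldimethylsilyl)oxy]-2-[(4S)-2,2,4-trimethyl-1,3-dioxolan-4-yl]ethyl}-3-(hydroxymethyl)-3-methyl-1-(propan-2-yl)cyclopentan-1-ol | CC(C)(C)[Si](C)(C)O[C@H](C[C@](C)(O1)COC1(C)C)[C@@H]2[C@@](O)(C(C)C)CC[C@@]2(C)CO | intermediate
19 | (1R,4S,5R,6R,8S)-6-TBSO-9,10-secodaucane-4,8,9,10-tetraol | CC(C)(C)[Si](C)(C)O[C@H](C[C@](C)(O)CO)[C@@H]1[C@@](O)(C(C)C)CC[C@@]1(C)CO | intermediate
20 | (1R,4S,5R,6R,8S)-6-TBSO-4,8-dihydroxy-9,10-secodaucane-9,10-dial | CC(C)(C)[Si](C)(C)O[C@H](C[C@](C)(O)C=O)[C@@H]1[C@@](O)(C(C)C)CC[C@@]1(C)C=O | intermediate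
21 | 6α-TBSO-daucane-4β,8α,9α,10α-tetraol | CC(C)(C)[Si](C)(C)O[C@@H]1C[C@](C)(O)[C@H](O)[C@H](O)[C@]2(C)CC[C@](O)(C(C)C)[C@@H]12 | intermediate
22 | 8,9-acetonide of 21 | CC(C)(C)[Si](C)(C)O[C@@H]1C[C@](C)(O3)[C@H](OC3(C)C)[C@H](O)[C@]2(C)CC[C@](O)(C(C)C)[C@@H]12 | intermediate
23 | 8α,9α-(isopropylidenedioxy)daucane-4β,6α,10α-triol | O[C@@H]1C[C@](C)(O3)[C@H](OC3(C)C)[C@H](O)[C@]2(C)CC[C@](O)(C(C)C)[C@@H]12 | intermediate
24 | angelic acid, (Z)-2-methylbut-2-enoic acid | C/C=C(/C)C(=O)O | starting material
25 | angelic 2,4,6-trichlorobenzoic anhydride | C/C=C(/C)C(=O)OC(=O)c1c(Cl)cc(Cl)cc1Cl | intermediate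
26 | 6α,10α-bis(angeloyloxy)-8α,9α-(isopropylidenedioxy)daucan-4β-ol | C/C=C(/C)C(=O)O[C@@H]1C[C@](C)(O3)[C@H](OC3(C)C)[C@H](OC(=O)/C(C)=C\C)[C@]2(C)CC[C@](O)(C(C)C)[C@@H]12 | intermediate
27 | 6α,10α-bis(angeloyloxy)daucane-4β,8α,9α-triol (CNP0194216.1) | C/C=C(/C)C(=O)O[C@@H]1C[C@](C)(O)[C@H](O)[C@H](OC(=O)/C(C)=C\C)[C@]2(C)CC[C@](O)(C(C)C)[C@@H]12 | target

**Step count**

Total step count: 15. Longest linear sequence: 13 (steps 3–15, from (S)-citramalic acid).

**Steps most likely to fail**

Step 6. The hindered aluminium enolate may be captured too slowly, so that residual methylaluminium species consume the aldehyde, and facial or anti/syn control may erode. The fallback sets out from 8 and comes back at 15. It splits the union into separate events and changes the enolate metal. The same conjugate methylation of 8 with 13 is run alone, and enolate 14 is silylated with TMSOTf to give the trimethylsilyl enol ether F1. F1 can be purified and checked for enantiopurity. MeLi (THF, 0 °C) releases the regiodefined lithium enolate F2. Dicyclohexylboron chloride converts this into the dicyclohexylboron enolate F3. F3 adds to 12 at −78 °C through a short-bonded, tighter chair, the most dependable source of anti aldols from ring ketones. Buffered H2O2 work-up gives 15.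

Step 11. The two hindered aldehydes may simply be reduced to alcohols instead of coupling, or the coupling may take the wrong face or give a trans-diol. The fallback sets out from 20 and comes back at 21. It separates ring closure from oxygenation. Double Wittig methylenation (Ph3P=CH2, enough excess to cover the free hydroxyls) gives the divinyl compound F4. Ring-closing metathesis with a second-generation NHC-ligated ruthenium isopropoxybenzylidene catalyst (toluene, 80 °C) gives the Δ9-cycloheptene F5. OsO4·TMEDA (CH2Cl2, −78 °C) is then steered by a hydrogen bond from the allylic C8 hydroxyl to the α face. That face is also free of the two β-methyl groups, so the product is the osmate(VI) ester–TMEDA chelate F6. Cleavage with aqueous sodium sulfite returns 21.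

Step 12. Ketalisation may settle on the O9/O10 pair or give a mixture that does not converge, so that O10 is not left free. The fallback sets out from 21 and comes back at 27. It protects O9 alone instead of tying O8 to O9.
- Bu2SnO (toluene, reflux, −H2O) gives the dibutylstannylene acetal F7. It is drawn across O9/O10, and the O8/O9 isomer would activate the same oxygen, because O9 is the secondary, equatorial member of either five-membered stannylene.
- PMBCl with Bu4NI (cat.) at 90 °C, followed by aqueous KF work-up, gives the 9-O-PMB ether F8.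
- TBAF gives the 6,10-diol F9.
- Acylation with anhydride 25 as in step 14 gives the bis-angelate F10.
- DDQ in CH2Cl2/pH 7 buffer removes the PMB group under neutral conditions that leave electron-poor angelate alkenes alone, which gives 27.

**Further compounds**

F1 | step 6 | (R)-{[3-(benzyloxymethyl)-3-methylcyclopent-1-en-1-yl]oxy}trimethylsilane | C[Si](C)(C)OC1=C[C@](C)(COCc2ccccc2)CC1
F2 | step 6 | lithium (R)-3-(benzyloxymethyl)-3-methylcyclopent-1-en-1-olate | [Li]OC1=C[C@](C)(COCc2ccccc2)CC1
F3 | step 6 | dicyclohexylboron enolate of the same ketone | C1CCCCC1B(C2CCCCC2)OC3=C[C@](C)(COCc4ccccc4)CC3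
F4 | step 11 | 9,10-bis(methylidene) (divinyl) analogue of 20 | CC(C)(C)[Si](C)(C)O[C@H](C[C@](C)(O)C=C)[C@@H]1[C@@](O)(C(C)C)CC[C@@]1(C)C=C
F5 | step 11 | 6α-TBSO-dauc-9-ene-4β,8α-diol | CC(C)(C)[Si](C)(C)O[C@@H]1C[C@](C)(O)C=C[C@]2(C)CC[C@](O)(C(C)C)[C@@H]12
F6 | step 11 | 9α,10α-osmate(VI) ester of 21, TMEDA chelate | CC(C)(C)[Si](C)(C)O[C@@H]1C[C@](C)(O)[C@H](O3)[C@H](O[Os]3(=O)=O)[C@]2(C)CC[C@](O)(C(C)C)[C@@H]12.CN(C)CCN(C)C
F7 | step 12 | 9,10-O-dibutylstannylene acetal of 21 | CC(C)(C)[Si](C)(C)O[C@@H]1C[C@](C)(O)[C@H](O3)[C@H](O[Sn]3(CCCC)CCCC)[C@]2(C)CC[C@](O)(C(C)C)[C@@H]12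
F8 | step 12 | 9-O-(4-methoxybenzyl) ether of 21 | CC(C)(C)[Si](C)(C)O[C@@H]1C[C@](C)(O)[C@H](OCc3ccc(OC)cc3)[C@H](O)[C@]2(C)CC[C@](O)(C(C)C)[C@@H]12
F9 | step 12 | 9α-(4-methoxybenzyloxy)daucane-4β,6α,8α,10α-tetraol | O[C@@H]1C[C@](C)(O)[C@H](OCc3ccc(OC)cc3)[C@H](O)[C@]2(C)CC[C@](O)(C(C)C)[C@@H]12
F10 | step 12 | 6α,10α-bis(angeloyloxy)-9α-(4-methoxybenzyloxy)daucane-4β,8α-diol | C/C=C(/C)C(=O)O[C@@H]1C[C@](C)(O)[C@H](OCc3ccc(OC)cc3)[C@H](OC(=O)/C(C)=C\C)[C@]2(C)CC[C@](O)(C(C)C)[C@@H]12
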